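**Two rates.** Compare two rates at one moment before you predict any yield.

| flask | starting material | first nucleophile | second nucleophile | protic impurity | temperature | remark | time |
|---|---|---|---|---|---|---|---|
| north-west | 0.12 M | 4 equiv | 2.5 equiv | 0.024 M | 20 °C | run made earlier |  |
| east | 0.48 M | 4 equiv | 2.5 equiv | 0.024 M | 50 °C | run made earlier |  |
| south-east | 0.24 M | 4 equiv | 1.2 equiv | 0.024 M | 20 °C | run made earlier |  |
| alpha | 0.24 M | 4.00 equiv | 2.50 equiv | 0.0240 M | 25 °C |  | 10 min |
| zeta | 0.24 M | 4.00 equiv | 2.50 equiv | 0.0240 M | 50 °C |  | 10 min |
| epsilon | 0.24 M | 4.00 equiv | 2.50 equiv | 0.0240 M |  | at 75 °C until 3.0 min, from then on at 25 °C | 10 min |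
| eta | 0.24 M | 4.00 equiv | 2.50 equiv | 0.0240 M | 75 °C |  | 10 min |

- north-west (time / min: target / %): 1.33: 5; 4.00: 15; 6.00: 18; 10.0: 31
- east (time / min: target / %): 0.667: 28; 1.33: 51; 2.50: 65; 3.00: 68
- south-east (time / min: target / %): 2.50: 9; 5.00: 15; 8.00: 25; 10.0: 29

(readings scatter by 1.5 percentage points)

- the analysis behind the earlier runs scatters by 1.5 percentage points, standard deviation

* the flask that comes out highest in amount of target, in percent of the starting material charged, or "all alike" when all lie within 1.5 percentage points (alpha / zeta / epsilon / eta / all alike)
* target at the end, in percent of the starting material charged, alpha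
* target at the end, in percent of the starting material charged, zeta
* target at the end, in percent of the starting material charged, epsilon
* target at the end, in percent of the starting material charged, eta

**Cold runs.** North-west and south-east reach 31% and 29% at 10.0 min, although south-east holds twice the c(first nucleophile). So I read the loss of starting material as first order and independent of the nucleophiles. I take that loss as the clock of a flask, with the nucleophiles sharing out what it releases. Since c(first nucleophile)/c(second nucleophile) also doubled while the two last readings stand 2 percentage points apart, with a scatter of 1.5 points, I read the diversion at 20 °C as too small to see.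

**Hot split.** East flattens near 68%, and I read this flattening as a split, not a decay. Its readings give a first-order constant of 1.04 min⁻¹, so a life of 0.959 min. Corrected for the unfinished part at 3.00 min, I read the plateau as 71.1%. I carry the capture ratio ρ, the rate forming target over the rate diverting material elsewhere at the same moment, a selectivity read here as 2.46. I take ρ as proportional to c(first nucleophile)/c(second nucleophile).

**My reckoning.** Zeta has east's temperature and the same ratio of nucleophiles, and its protic impurity is hardly any of its first nucleophile, so ρ carries over. Its 10 min is ten times the life, so zeta should finish near 71.1%. Since I read ρ as falling on warming, I put epsilon and eta below zeta. After north-west's 31% at 20 °C, I expect alpha at 25 °C to be unfinished. My pick is zeta.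

**The forecast.** It names epsilon, with alpha 50%, zeta 58%, epsilon 60% and eta 32%: “a hot start then cooling should win”. We part on zeta.

**The outcome.** Alpha gives 43.0%, zeta 73.7%, epsilon 58.5% and eta 58.5%, so zeta leads.

    starting material → intermediate (k = 0.0130 s⁻¹, Ea = 78.0 kJ mol⁻¹)
    first nucleophile + intermediate → target (k = 1.80 L mol⁻¹ s⁻¹, Ea = 39.0 kJ mol⁻¹)
    second nucleophile + intermediate → other capture product (k = 0.960 L mol⁻¹ s⁻¹, Ea = 67.0 kJ mol⁻¹)
    first nucleophile + protic impurity → quenched reagent (k = 0.0480 L mol⁻¹ s⁻¹, Ea = 53.0 kJ mol⁻¹)
    (constants at 50 °C)

**The split.** In zeta at 0.890 min, the intermediate goes to target 2.8 times as fast as to other capture product, against my 2.46 read from east, and zeta ends at 73.7% against my 71.1%. Raising the first nucleophile to 6.80 equiv scales my ρ to 4.19, a share of 80.7%, and that neighbour of zeta gives 83.0%.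

The data come from a simulation for an exercise; scatter was added.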